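We treat Z and G as one pool and ask how it splits. Z is the limiting reagent, with L at 2.50 equiv, so the balance of Z reads Z + G = 100 − E, in percent of the Z charged.

| flask | Z | L | J | temperature | remark | time |
|---|---|---|---|---|---|---|
| delta | 0.070 M | 2.5 equiv | 0.5 mol% | 22 °C | run made earlier |  |
| theta | 0.11 M | 2.5 equiv | 0.5 mol% | 50 °C | run made earlier |  |
| beta | 0.050 M | 2.5 equiv | 0.75 mol% | 22 °C | run made earlier |  |
| red | 0.050 M | 2.50 equiv | 0.5 mol% | 60 °C |  | 4.0 min |
| violet | 0.050 M | 2.50 equiv | 0.5 mol% |  | at 10 °C until 80 s, from then on at 60 °C | 4.0 min |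
| grey | 0.050 M | 2.50 equiv | 0.5 mol% | 35 °C |  | 4.0 min |
| ochre | 0.050 M | 2.50 equiv | 0.5 mol% | 10 °C |  | 4.0 min |

| run | time / min | G / % | E / % |
|---|---|---|---|
| delta | 6.00 | 5.0 | 89.6 |
| delta | 12.0 | 0.9 | 98.8 |
| delta | 20.0 | 0 | 99.6 |
| delta | 25.0 | 0.3 | 99.5 |
| theta | 1.50 | 5.9 | 79.5 |
| theta | 3.00 | 0.8 | 95.9 |
| theta | 5.00 | 0.1 | 99.2 |
| theta | 6.00 | 0.2 | 100.0 |
| beta | 6.00 | 8.1 | 84.6 |
| beta | 12.0 | 0.4 | 98.4 |
| beta | 20.0 | 0.4 | 99.2 |
| beta | 25.0 | 0 | 99.6 |

(standard deviation of a reading: 0.5 percentage points)

- the earlier runs were read with a standard deviation of 0.5 percentage points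

1. the flask with the highest amount of G, in percent of the Z charged ("all alike" if they lie within 1.5 percentage points) (red / violet / grey / ochre / all alike)
2. final G, as a percentage of the Z charged, in red
3. final G, as a percentage of the Z charged, in violet
4. final G, as a percentage of the Z charged, in grey
5. final G, as a percentage of the Z charged, in ochre

Does G merely pass through, or does it stand in balance with Z? We take the first reading of each run, with Z from that balance. G/Z is 0.926 in delta and 1.11 in beta, both at 22 °C but with different loadings of J. In theta, at 50 °C, it is 0.404. So we read the ratio as a balance that follows temperature. Taking its logarithm as straight in temperature between delta and theta, we expect 0.301 at 60 °C and 0.630 at 35 °C. At 10 °C the balance ratio, G over Z, should be r = 1.32.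

How much pool is left at 4.0 min? The first readings give a first-order constant for the pool. Scaled by J charged times L charged to our flasks, it is 0.192 /min from delta, 0.208 /min from beta and 0.218 /min from theta. Beta's figure is 1.08 times delta's at the same temperature, and theta's is 1.14 times delta's. Again we take the logarithm as straight in temperature between delta and theta. That gives 0.228 /min at 60 °C, 0.204 /min at 35 °C and 0.182 /min at 10 °C. The last temperature lies below both runs, so that constant is an extrapolation. The pool at 4.0 min is then 40.1% in red, 44.2% in grey and 48.2% in ochre. Violet spends 80 s at 10 °C and the rest at 60 °C, so its pool is 42.7%.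

G is the share r over one plus r of that pool. Violet ends at 60 °C, so we split its pool by red's ratio. That gives 9.27% in red, 9.86% in violet, 17.1% in grey and 27.4% in ochre, which is the highest.

The forecast stood at 4.3%, 5.8%, 13.3% and 29% for red, violet, grey and ochre, with ochre first (“Cold flasks hold the most G.”), and these differ from our figures.

The flasks give 9.97%, 12.8%, 15.0% and 38.9%, with ochre first.

    Z + Q ⇌ Q + G (K = 0.750, k = 450 /M/s, Ea = 46.0 kJ/mol, ΔH = −28.0 kJ/mol)
    Q + G ⇌ D (K = 20.0 /M, k = 2800 /M/s, Ea = 44.0 kJ/mol, ΔH = −51.0 kJ/mol)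
    L + D → Q + E (k = 27.0 /M/s, Ea = 55.0 kJ/mol)
    L + J → Q + X (k = 0.490 /M/s, Ea = 51.0 kJ/mol)
    (constants at 35 °C)

Red gives 9.97% against our 9.27%. Ochre gives 38.9% against our 27.4%: its G/Z is 1.01, below r, and 8.63% of the catalyst is still J. Splitting its simulated pool by r gives 44.1% of G, against 38.9%. The neighbour with 0.85 mol% of J holds E at 38.0%, so r gives 35.3%; it holds 34.3%, at G/Z 1.26. The neighbour with 1.2 mol% holds E at 51.4%, so r gives 27.7%; it holds 27.7%.

The earlier runs and the new flask were computed on assumed constants.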